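Count the reagent, not the solid substrate, in this closed, stirred flask.

all flasks: solid substrate 0.80 M; reagent 1.44 M

|  | temperature | remark | time |
|---|---|---|---|
| delta | 25 °C | the very flask that is asked about, followed so far |  |
| beta | 31 °C | run made earlier |  |
| flask | 25 °C |  | 30 h |

- delta (time / h: target / %, solid substrate / %): 4.00: 22.5, 66.2; 8.00: 25.8, 61.2; 10.0: 27.0, 60.2; 15.0: 26.2, 59.1; 20.0: 26.5, 60.6
- beta (time / h: target / %, solid substrate / %): 4.00: 22.1, 65.8; 8.00: 26.1, 60.3; 10.0: 26.4, 61.2; 15.0: 26.7, 58.6; 20.0: 26.8, 58.3

(readings scatter by 0.5 percentage points)

- Monday's: at 30 h take out 90% of the target then present, then wait 2.5 d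
- Friday's: change nothing and wait 2.5 d more
- Saturday's: at 30 h add reagent, 50.0% of the amount charged, then wait 2.5 d
- Sunday's: at 30 h raise the temperature by 20 K, then wait 2.5 d

- solid substrate is a solid; its amount is given per volume of the solution
- target that was removed still counts
- the numbers in the tables scatter by 0.5 percentage points (one standard deviation)
- at the start none of the solid substrate is in solution
- additions bring no volume worth counting

1. target, in percent of the solid substrate first charged, at 30 h
2. what to do for the largest gain in target; "none" if nothing gains more than 2 percentage points (Monday's / Friday's / Saturday's / Sunday's / none)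
3. target present, with what was taken out counted in, in percent of the solid substrate first charged, after Saturday's
4. target present, with what was taken out counted in, in percent of the solid substrate first charged, after Sunday's

In the delta run the target lay flat from 10.0 h on, at a mean of 26.6%, with solid substrate near 60.6%. I assumed one reagent per target, and a steady dissolved part while solid lies there. I call Q, target over free reagent at rest, the split ratio; on its scale, Q equal to 1 is the even split between bound and free.

Q = 0.213 M / 1.23 M = 0.173

b = Q / (1 + Q) = 0.148

Here b is the share of the reagent bound in target, so I reckoned target as b times the reagent present, for this flask while solid lasts.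

Saturday's: 39.9%

Monday's, removed target counted: 46.9%

So Monday's came out above Saturday's. Was one number enough? The beta run, at 31 °C, has a mean of 26.6% and so Q = 0.174, level with the delta run, which promised Sunday's little. By my reckoning Monday's new target, 20 percentage points, asks for a third of the solid substrate read at 20.0 h in the delta run.

The forecast, holding that “target/reagent is fixed”, gave 26.6% now, Monday's as best, 39.9% after Saturday's and 26.7% after Sunday's.

The flask gave 26.2%, with Monday's best at a gain of 20 points, then 39.3% after Saturday's and 27.4% after Sunday's.

    starting material + reagent ⇌ target (K = 1.55 /M, k = 0.00117 /M/s, Ea = 69.0 kJ/mol, ΔH = 2.00 kJ/mol)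
    solid substrate ⇌ starting material, rate k2*(cs2 - [starting material]) while solid is left; crystals form when [starting material] > cs2 (solubility = 0.110 M, k = 3.93 × 10⁻⁴ /s)
    (constants at 25 °C)

In this flask at 30.0 h, the forward half-life of starting material passing with reagent into target was 0.13 h, far shorter than the 30 h waited. The backward rate of that step stood at >99.9% of its forward rate, which is equilibrium (thermodynamic control), and this flask held 13.7% as starting material. Its state gives Q = 0.170. Carried to the same flask charged with 0.36 M of reagent, the reading-based b gives 6.64% target, and that flask holds 6.55%.

The numbers in the tables stem from a simulated flask with made-up constants; noise was put on by code.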